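Of the molecules of starting material that free catalyst binds, 11.5% go on to target and the rest fall back. That share is the commitment to catalysis: the chance that catalyst intermediate A goes forward, with rate constant 10.7 /s, rather than back, with 82.1 /s, reckoned as forward over forward plus back.

    starting material + free catalyst ⇌ catalyst intermediate A (K1 = 1790 /M, k1 = 1.47 × 10⁵ /M/s)
    catalyst intermediate A → free catalyst + target (k2 = 10.7 /s)
    second substrate + free catalyst ⇌ catalyst intermediate B (K3 = 4050 /M, k3 = 1.98 × 10⁶ /M/s)
    catalyst intermediate B → free catalyst + second product (k4 = 30.7 /s)
    crystals ⇌ target, rate k5*(cs5 - [target]) while solid is left; crystals form when [target] > cs5 (cs5 = 0.012 mM, k5 = 8.96 /s)
    free catalyst + added ligand ⇌ idle complex (K6 = 3.2 × 10⁶ /M, k6 = 69500 /M/s)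

starting material 0.50 mM; second substrate 0.500 equiv; free catalyst 1.3 mol%; added ligand 5.8 µM; time 30 s

* the target and crystals together standing at 30 s, as a percentage of the starting material charged
* the change that raises the amount of target and crystals together at 30 s, in percent of the starting material charged most ("none" if none brings more than 2 percentage points) (cedar / oak / larch / none)
* amount of target and crystals together at 30 s, in percent of the starting material charged, after cedar

- cedar: doubling the dissolution coefficient of step 5, all else as stated
- oak: doubling the solubility in step 5, all else as stated
- larch: doubling the amount of free catalyst, all else as stated

- amounts and yields of target count crystals too
- given per volume of solution although it is solid: crystals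
- run time (flask): 30 s

Free catalyst therefore clears starting material with the effective constant 16900 /M/s, the binding constant times the commitment. Multiply this by the free catalyst and the time and you have an exponent; the fraction of the charge turned into target and crystals is one minus e to its negative.

Two of us disputed the free share. My colleague held that added ligand, 0.0116 of the starting material, is a trace, so the catalyst charge counts in full: the exponent is 3.30 and y is 96.3%.

I held that ligand must be measured against the catalyst, of which it makes 89.2%, and that free catalyst meets ligand at its charge with a time constant of 2.48 s, shorter than the 30 s given. That is a time constant and not the time the binding takes, so to reckon with the binding balance from the start is an estimate of mine. Counting catalyst outside idle complex as free, the binding balance leaves a free share of 25.1%. The exponent is then 0.830 and y is 56.4%. I leave out second substrate, and I cannot size that error.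

The same balance with the catalyst doubled gives 97.7%, so I name larch. Cedar and oak act behind the round, on forms that are counted together, so after cedar I keep 56.4%.

The forecast sides with me, though its number differs slightly from mine: 55%, within 50% to 60%, then larch as best and 55% after cedar, since “The crystallisation step only moves target between solution and solid and nothing feeds back on the catalysis”.

The simulation gives 54.8% at 30 s, 54.8% after cedar, and larch as best with a gain of 41 percentage points. The forecast holds, and my colleague's figure stands above the result.

My colleague's ground lies in the neighbour flask charged with 0.0014 mM of added ligand: there free catalyst stands at 71.6%, idle complex at 20.1%, and y reaches 85.3%, where 11.5% on that end share gives 90.6%. In the flask as charged, part of the shortfall lies at the fork of catalyst intermediate A and part in the time given. Removing the backward run sets the commitment to one and multiplies the exponent by 8.70, and that simulated run reaches 99.8%.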